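The dihydrofuran ring is disconnected across C3a–C3 and O1–C2. This exploits two features: on the benzo ring, O1 at C7a lies para to the substituted carbon C5, the oxygen pattern of 1,4-benzoquinone, and C2 carries a para-hydroxylated aryl ring, so that C2–C3 with both aryl groups is a 4-hydroxystilbene whose C3 terminus is nucleophilic. A chiral phosphoric acid-catalysed (3+2) annulation of a commercial catechol stilbene with benzoquinone therefore forms the C3a–C3 bond, closes the ring O1–C2–C3–C3a–C7a and sets both stereocentres trans in one operation. The phenol left at C5 becomes a triflate for Heck attachment of the styryl arm, and global O-deprotection ends the route.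

Key step: step 1

Assumption: the route is written for the enantiomer of the phosphoric acid TRIP (3,3'-bis(2,4,6-triisopropylphenyl)-1,1'-binaphthyl-2,2'-diyl hydrogen phosphate) whose shielding of one alkene face leads to the (2S,3S) series.

Step 1
Reactants: 1 4-[(E)-2-(3,5-dimethoxyphenyl)ethenyl]benzene-1,2-diol (3'-hydroxypterostilbene); 2 1,4-benzoquinone
Product: 4 (2S,3S)-2-(3,4-dihydroxyphenyl)-3-(3,5-dimethoxyphenyl)-2,3-dihydro-1-benzofuran-5-ol, via hydroquinone para-quinone methide 3 (not isolated)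
Conditions: TRIP (10 mol %, one enantiomer, selected for (2S,3S)-4), 4 Å MS, CH2Cl2/toluene 1:1, −30 °C, slow addition of 2 (1.05 equiv), argon, dark
Reagents that add atoms: none
Why: The phosphoric acid binds the para-hydroxyl of 1 through P=O and a carbonyl of 2 through P–OH, the alkene carbon of 1 that bears the 3,5-dimethoxyphenyl ring (the vinylogous phenol terminus) adds to C2 of the quinone to form the C3a–C3 bond, the adduct tautomerises to the hydroquinone para-quinone methide 3, and the hydroquinone hydroxyl next to the new bond adds to the methide carbon to form O1–C2. The closest known reaction type is the chiral Brønsted acid-catalysed formal (3+2) cycloaddition of 1,4-benzoquinones and quinone monoimines with enecarbamates and hydroxystyrenes to 2,3-dihydrobenzofuran-5-ols, together with the acid-promoted racemic annulation of quinones with propenyl- and styryl-arenes. The dihydrofuran ring is closed as a stepwise (3+2) annulation, conjugate C–C addition being followed by a 5-exo-trig oxa-1,6-addition to the quinone methide. C3 is set in the C–C bond-forming event by the catalyst, which shields one face of the hydrogen-bonded alkene, and C2 is set in the ring closure by C3, the catechol ring entering anti to the 3-aryl group, which is also the thermodynamic result because the closure is reversible through 3. The step needs C–C bonding at the alkene rather than at the dimethoxyphenyl ring, no redox exchange between catechol and quinone, and a trans disposition of the two aryl groups; the para-hydroxyl push in 1, low temperature with slow addition of 2 in the dark, and the anti preference of the closure secure these.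

Step 2
Reactants: 4 (2S,3S)-2-(3,4-dihydroxyphenyl)-3-(3,5-dimethoxyphenyl)-2,3-dihydro-1-benzofuran-5-ol
Product: 5 (2S,3S)-3-(3,5-dimethoxyphenyl)-2-(2,2-diphenyl-1,3-benzodioxol-5-yl)-2,3-dihydro-1-benzofuran-5-ol
Conditions: Ph2CCl2 (1.2 equiv), K2CO3, MeCN, 25 °C, argon
Reagents that add atoms: dichlorodiphenylmethane, ClC(Cl)(c1ccccc1)c1ccccc1
Why: Ketalisation of a catechol, in which dichlorodiphenylmethane alkylates the two neighbouring oxygens in succession and the second C–O bond forms intramolecularly to the benzodioxole, whereas the lone C5 hydroxyl can only give a labile chloro-ether that reverts on aqueous work-up; no stereocentre is touched.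

Step 3
Reactants: 5 (2S,3S)-3-(3,5-dimethoxyphenyl)-2-(2,2-diphenyl-1,3-benzodioxol-5-yl)-2,3-dihydro-1-benzofuran-5-ol
Product: 6 (2S,3S)-3-(3,5-dimethoxyphenyl)-2-(2,2-diphenyl-1,3-benzodioxol-5-yl)-2,3-dihydro-1-benzofuran-5-yl trifluoromethanesulfonate
Conditions: PhNTf2 (1.2 equiv), Et3N, DMAP (cat.), CH2Cl2, 0 °C → 25 °C
Reagents that add atoms: N-phenylbis(trifluoromethanesulfonimide), O=S(=O)(N(c1ccccc1)S(=O)(=O)C(F)(F)F)C(F)(F)F
Why: Aryl triflate formation by O-sulfonylation of the only remaining phenol with a mild triflyl donor, which leaves the electron-rich arenes, the ketal and both stereocentres untouched.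

Step 4
Reactants: 6 (2S,3S)-3-(3,5-dimethoxyphenyl)-2-(2,2-diphenyl-1,3-benzodioxol-5-yl)-2,3-dihydro-1-benzofuran-5-yl trifluoromethanesulfonate; 7 1-ethenyl-3,5-dimethoxybenzene (3,5-dimethoxystyrene)
Product: 8 5-[(2S,3S)-3-(3,5-dimethoxyphenyl)-5-[(E)-2-(3,5-dimethoxyphenyl)ethenyl]-2,3-dihydro-1-benzofuran-2-yl]-2,2-diphenyl-1,3-benzodioxole
Conditions: 7 (1.5 equiv), PdCl2(PPh3)2 (5 mol %), LiCl, Et3N, DMF, 100 °C
Reagents that add atoms: none
Why: Mizoroki–Heck reaction in which the aryl triflate adds oxidatively to zerovalent palladium, the chloride additive keeps the neutral pathway so that the aryl group is delivered to the terminal alkene carbon, and syn β-hydride elimination gives the (E)-stilbene, with no free phenol present that could disturb C2 or C3.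

Step 5
Reactants: 8 5-[(2S,3S)-3-(3,5-dimethoxyphenyl)-5-[(E)-2-(3,5-dimethoxyphenyl)ethenyl]-2,3-dihydro-1-benzofuran-2-yl]-2,2-diphenyl-1,3-benzodioxole
Product: 9 4-[(2S,3S)-3-(3,5-dihydroxyphenyl)-5-[(E)-2-(3,5-dihydroxyphenyl)ethenyl]-2,3-dihydro-1-benzofuran-2-yl]benzene-1,2-diol
Conditions: BBr3 (excess), CH2Cl2, −78 °C → 0 °C; then H2O
Reagents that add atoms: none
Why: Lewis-acid ether cleavage in which BBr3 removes the four aryl methyl groups by bromide attack on the O-coordinated methyls and opens the benzophenone ketal to the catechol borate, hydrolysis then freeing the six phenols, while C3 is untouched and C2, should its benzylic C–O bond ionise reversibly, should re-close trans under the control of C3.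

Compound list
1 | 4-[(E)-2-(3,5-dimethoxyphenyl)ethenyl]benzene-1,2-diol (3'-hydroxypterostilbene) | COc1cc(OC)cc(/C=C/c2ccc(O)c(O)c2)c1 | starting material
2 | 1,4-benzoquinone | O=C1C=CC(=O)C=C1 | starting material
3 | 4-[(2S)-2-(2,5-dihydroxyphenyl)-2-(3,5-dimethoxyphenyl)ethylidene]-2-hydroxycyclohexa-2,5-dien-1-one (hydroquinone para-quinone methide, one methide geometry drawn) | Oc1ccc(O)c(c1)[C@H](c1cc(OC)cc(OC)c1)/C=C1/C=CC(=O)C(O)=C1 | intermediate
4 | (2S,3S)-2-(3,4-dihydroxyphenyl)-3-(3,5-dimethoxyphenyl)-2,3-dihydro-1-benzofuran-5-ol | Oc1ccc2c(c1)[C@H](c1cc(OC)cc(OC)c1)[C@@H](c1ccc(O)c(O)c1)O2 | intermediate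
5 | (2S,3S)-3-(3,5-dimethoxyphenyl)-2-(2,2-diphenyl-1,3-benzodioxol-5-yl)-2,3-dihydro-1-benzofuran-5-ol | Oc1ccc2c(c1)[C@H](c1cc(OC)cc(OC)c1)[C@@H](c1ccc3OC(c4ccccc4)(c4ccccc4)Oc3c1)O2 | intermediate
6 | (2S,3S)-3-(3,5-dimethoxyphenyl)-2-(2,2-diphenyl-1,3-benzodioxol-5-yl)-2,3-dihydro-1-benzofuran-5-yl trifluoromethanesulfonate | O=S(=O)(Oc1ccc2c(c1)[C@H](c1cc(OC)cc(OC)c1)[C@@H](c1ccc3OC(c4ccccc4)(c4ccccc4)Oc3c1)O2)C(F)(F)F | intermediate
7 | 1-ethenyl-3,5-dimethoxybenzene (3,5-dimethoxystyrene) | C=Cc1cc(OC)cc(OC)c1 | starting material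
8 | 5-[(2S,3S)-3-(3,5-dimethoxyphenyl)-5-[(E)-2-(3,5-dimethoxyphenyl)ethenyl]-2,3-dihydro-1-benzofuran-2-yl]-2,2-diphenyl-1,3-benzodioxole | COc1cc(OC)cc(/C=C/c2ccc3c(c2)[C@H](c2cc(OC)cc(OC)c2)[C@@H](c2ccc4OC(c5ccccc5)(c5ccccc5)Oc4c2)O3)c1 | intermediate
9 | 4-[(2S,3S)-3-(3,5-dihydroxyphenyl)-5-[(E)-2-(3,5-dihydroxyphenyl)ethenyl]-2,3-dihydro-1-benzofuran-2-yl]benzene-1,2-diol | Oc1cc(O)cc(/C=C/c2ccc3c(c2)[C@H](c2cc(O)cc(O)c2)[C@@H](c2ccc(O)c(O)c2)O3)c1 | target

Total step count: 5
Longest linear sequence: 5 steps (1 → 4 → 5 → 6 → 8 → 9)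

Steps most likely to fail

Step 1. The free catechol of 1 may undergo redox exchange with the quinone, the two faces of a 1,2-diarylalkene may be discriminated poorly, and the dimethoxyphenyl ring may compete as the nucleophile. The fallback sets out from 1 and comes back at 5. The catechol is masked first with dichlorodiphenylmethane (K2CO3, MeCN, 25 °C) to give 5-[(E)-2-(3,5-dimethoxyphenyl)ethenyl]-2,2-diphenyl-1,3-benzodioxole F1, which cannot be oxidised by the quinone. An achiral Lewis acid-catalysed (3+2) annulation of F1 with 2 (Sc(OTf)3, MeCN, 0 °C) should then give the trans adduct as a racemate, that is 5 together with its mirror image (2R,3R)-3-(3,5-dimethoxyphenyl)-2-(2,2-diphenyl-1,3-benzodioxol-5-yl)-2,3-dihydro-1-benzofuran-5-ol F2. Preparative chromatography on a chiral stationary phase removes F2, and the route continues from 5.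

Step 5. During ether cleavage the benzylic C2–O1 bond may ionise, and the acid may induce cationic cyclisation or oligomerisation through the stilbene double bond. The fallback sets out from 6 and comes back at 9; it moves the Lewis-acid step to a stage where no stilbene exists and ends with a mild ester cleavage. BBr3 (CH2Cl2, −78 °C → 0 °C) applied to 6 should give (2S,3S)-2-(3,4-dihydroxyphenyl)-3-(3,5-dihydroxyphenyl)-2,3-dihydro-1-benzofuran-5-yl trifluoromethanesulfonate F3, the aryl triflate being inert to BBr3. Acetylation (Ac2O, pyridine, 0 °C) gives (2S,3S)-2-(3,4-diacetoxyphenyl)-3-(3,5-diacetoxyphenyl)-2,3-dihydro-1-benzofuran-5-yl trifluoromethanesulfonate F4. A Mizoroki–Heck reaction of F4 with commercial 3,5-diacetoxystyrene (C=Cc1cc(OC(C)=O)cc(OC(C)=O)c1) under the conditions of step 4 gives the hexaacetate of the target F5. Methanolysis (catalytic K2CO3, degassed MeOH, 0 °C) then releases 9 under conditions that can neither ionise C2–O1 nor protonate the alkene.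

Step 4. Oxidative addition of the electron-rich triflate may be slow, arylation may occur in part at the internal alkene carbon, and the triflate may be hydrolysed. The fallback sets out from 6 and 7 and comes back at 8. Cross-metathesis of 7 with vinylboronic acid pinacol ester (C=CB1OC(C)(C)C(C)(C)O1; second-generation Grubbs catalyst, CH2Cl2, 40 °C) should give 2-[(E)-2-(3,5-dimethoxyphenyl)ethenyl]-4,4,5,5-tetramethyl-1,3,2-dioxaborolane F6. A Suzuki–Miyaura coupling of F6 with 6 (PdCl2(dppf), K3PO4, dioxane/H2O, 80 °C) gives 8, with the site of C–C bond formation and the alkene geometry fixed by the boronate and not by the regiochemistry of insertion.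

Further compounds
F1 | step 1 | 5-[(E)-2-(3,5-dimethoxyphenyl)ethenyl]-2,2-diphenyl-1,3-benzodioxole | COc1cc(OC)cc(/C=C/c2ccc3OC(c4ccccc4)(c4ccccc4)Oc3c2)c1
F2 | step 1 | (2R,3R)-3-(3,5-dimethoxyphenyl)-2-(2,2-diphenyl-1,3-benzodioxol-5-yl)-2,3-dihydro-1-benzofuran-5-ol | Oc1ccc2c(c1)[C@@H](c1cc(OC)cc(OC)c1)[C@H](c1ccc3OC(c4ccccc4)(c4ccccc4)Oc3c1)O2
F3 | step 5 | (2S,3S)-2-(3,4-dihydroxyphenyl)-3-(3,5-dihydroxyphenyl)-2,3-dihydro-1-benzofuran-5-yl trifluoromethanesulfonate | O=S(=O)(Oc1ccc2c(c1)[C@H](c1cc(O)cc(O)c1)[C@@H](c1ccc(O)c(O)c1)O2)C(F)(F)F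
F4 | step 5 | (2S,3S)-2-(3,4-diacetoxyphenyl)-3-(3,5-diacetoxyphenyl)-2,3-dihydro-1-benzofuran-5-yl trifluoromethanesulfonate | O=S(=O)(Oc1ccc2c(c1)[C@H](c1cc(OC(C)=O)cc(OC(C)=O)c1)[C@@H](c1ccc(OC(C)=O)c(OC(C)=O)c1)O2)C(F)(F)F
F5 | step 5 | hexaacetate of the target, 4-[(2S,3S)-3-(3,5-diacetoxyphenyl)-5-[(E)-2-(3,5-diacetoxyphenyl)ethenyl]-2,3-dihydro-1-benzofuran-2-yl]-1,2-phenylene diacetate | CC(=O)Oc1cc(OC(C)=O)cc(/C=C/c2ccc3c(c2)[C@H](c2cc(OC(C)=O)cc(OC(C)=O)c2)[C@@H](c2ccc(OC(C)=O)c(OC(C)=O)c2)O3)c1
F6 | step 4 | 2-[(E)-2-(3,5-dimethoxyphenyl)ethenyl]-4,4,5,5-tetramethyl-1,3,2-dioxaborolane | COc1cc(OC)cc(/C=C/B2OC(C)(C)C(C)(C)O2)c1
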